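A direct plan would start from a preformed carbocycle: 2-methylcyclopentane-1,3-dione A1 would be acyloxylated, dehydrogenated and dichlorinated to the achiral ene-dione A2, enlarged by one carbon under a chiral scandium catalyst to the cyclohexenedione A3, aminomethylenated to A4 and, last, joined with the enolate of the dienyl methyl ketone A5 to close the pyran.
Its weakest steps would be:
- the desymmetrising one-carbon ring expansion of A2 to A3: it alone would fix C7, by a catalytic reaction without precedent on an ene-dione, and attack at the other carbonyl, migration of the other carbon, cycloaddition or a second homologation could each intervene;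
- the dressing of the five-membered ring (acyloxylation, bromination–elimination, double chlorination): three steps that would add only two chlorine atoms and one C=C bond, one chlorine being lost again later;
- the final enolate addition–elimination with pyran closure: an excess of lithium enolate would meet the fully dressed, base-labile alpha-acyloxy dione, with three electrophilic sites (C4a, C5, C1), on the most precious material.

Plan of the new route
- Ring B of the target, together with C5, is the anhydrobase of a 4-methylpyrylium ion: C5 is the exocyclic carbon of a 4-methylene-4H-pyran (an enol-ether carbon in line with O2 through C3=C4–C4a=C5) and C6 is an acyl carbon. C7 is the alpha carbon of lactic acid, acylated by C8 and carrying C6 as its carboxyl carbon.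
- The retrosynthesis cuts C5–C6 (ring A), then C1–O2 and C4a–C8a (ring B), then C7–C8. This leaves a silyl ynone on the lactic acid acetal (Seebach dioxolanone) and a dienyl propynyl ketone.
- Forward, ring B arises first, as a pyrylium ion, from the two open-chain fragments. Ring A closes second, when C5 attacks the lactone carbonyl of the acetal, which also sets free the C7 hydroxyl.
- C7 comes from the chiral pool under auxiliary control, so no catalytic desymmetrisation is needed. Ring A is made in one bond from a methyl group, so no carbocycle has to be dressed. Union and both ring closures run in buffered acetic acid, so no strong base meets late material, and chlorine goes in last by a reaction type known on this ring system.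

Key step: step 6

Assumption: the acetal of (S)-lactic acid with 2,2-dimethylpropanal, 3-(trimethylsilyl)prop-2-ynal, both phosphorus ylides and prop-1-ynylmagnesium bromide are taken as purchased.
Remark: in the two chlorine-free bicyclic compounds C7 is labelled S and in the target R. Chlorine at C5 only reverses the CIP rank of C6 and C8; the centre itself is not touched.

Step 1
Reactants: 1 (2S,5S)-2-tert-butyl-5-methyl-1,3-dioxolan-4-one; 2 3-(trimethylsilyl)prop-2-ynal
Product: 4 (2S,5R)-2-tert-butyl-5-[1-hydroxy-3-(trimethylsilyl)prop-2-yn-1-yl]-5-methyl-1,3-dioxolan-4-one, via lithium enolate 3 (not isolated)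
Conditions: LiN(i-Pr)2 (1.1 equiv), THF, −78 °C; 2 (1.2 equiv), −78 °C; AcOH (1.2 equiv), −78 °C
Reagents that add atoms: none
Why: Seebach self-regeneration of stereocentres in an aldol addition: the tert-butyl group on the acetal carbon shields one face of the planar enolate, the aldehyde adds trans to it, and the quaternary carbon (the later C7) should form as (5R), the new C–C bond taking the place of the former C–H bond; the carbinol carbon forms as a mixture that step 2 removes.

Step 2
Reactants: 4 (2S,5R)-2-tert-butyl-5-[1-hydroxy-3-(trimethylsilyl)prop-2-yn-1-yl]-5-methyl-1,3-dioxolan-4-one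
Product: 5 (2S,5R)-2-tert-butyl-5-methyl-5-[3-(trimethylsilyl)prop-2-ynoyl]-1,3-dioxolan-4-one
Conditions: Dess–Martin periodinane (1.3 equiv), CH2Cl2, 0 °C → rt
Reagents that add atoms: none
Why: Dess–Martin oxidation of a secondary propargylic alcohol to the ynone under non-basic conditions, so that the beta-hydroxy lactone cannot undergo retro-aldol cleavage; both carbinol epimers converge and the quaternary centre has no alpha hydrogen.

Step 3
Reactants: 6 (S)-2-methylbutan-1-ol
Product: 8 (2E,4S)-2,4-dimethylhex-2-enal, via (S)-2-methylbutanal 7 (not isolated)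
Conditions: 2,2,6,6-tetramethylpiperidin-1-oxyl (1 mol %), KBr (10 mol %), aq NaOCl (1.1 equiv, pH 9.5), CH2Cl2, 0 °C; dried CH2Cl2 layer, Ph3P=C(Me)CHO (1.1 equiv), 40 °C
Reagents that add atoms: 2-(triphenylphosphoranylidene)propanal CC(C=O)=P(c1ccccc1)(c1ccccc1)c1ccccc1
Why: Nitroxyl/hypochlorite (Anelli) oxidation of the chiral-pool alcohol without racemisation, followed on the undistilled aldehyde solution by an E-selective Wittig olefination with a stabilised ylide; the (S) centre comes from the starting alcohol.

Step 4
Reactants: 8 (2E,4S)-2,4-dimethylhex-2-enal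
Product: 9 (2E,4E,6S)-N-methoxy-N,4,6-trimethylocta-2,4-dienamide
Conditions: Ph3P=CHC(O)N(OMe)Me (1.3 equiv), toluene, 90 °C
Reagents that add atoms: N-methoxy-N-methyl-2-(triphenylphosphoranylidene)acetamide CON(C)C(=O)C=P(c1ccccc1)(c1ccccc1)c1ccccc1
Why: Wittig olefination with the stabilised amide ylide under neutral conditions should give the (2E)-dienamide without gamma-deprotonation, so the allylic (S) centre is kept.

Step 5
Reactants: 9 (2E,4E,6S)-N-methoxy-N,4,6-trimethylocta-2,4-dienamide
Product: 10 (5E,7E,9S)-7,9-dimethylundeca-5,7-dien-2-yn-4-one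
Conditions: MeC≡CMgBr (1.5 equiv), THF, −20 → 0 °C; 1 M aq HCl, 0 °C
Reagents that add atoms: prop-1-yn-1-ylmagnesium bromide CC#C[Mg]Br
Why: Weinreb ketone synthesis: the alkynyl Grignard reagent adds 1,2 to the amide and the chelated tetrahedral intermediate survives until the acid quench, so neither over-addition nor conjugate addition to the dienyl chain is expected.

Step 6
Reactants: 5 (2S,5R)-2-tert-butyl-5-methyl-5-[3-(trimethylsilyl)prop-2-ynoyl]-1,3-dioxolan-4-one; 10 (5E,7E,9S)-7,9-dimethylundeca-5,7-dien-2-yn-4-one
Product: 15 (7S)-3-[(1E,3E,5S)-3,5-dimethylhepta-1,3-dien-1-yl]-7-hydroxy-7-methyl-6H-isochromene-6,8(7H)-dione, via morpholine enaminone 11 (not isolated), via open aminodienone 12 (not isolated), via pyrylium acetate 13 (not isolated), via 4-methylidene-4H-pyran 14 (not isolated)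
Conditions: 5, morpholine (1.05 equiv), MeOH (5 equiv), THF, 0 °C → rt; solvent change; 10 (1.1 equiv), toluene–AcOH 5:1, 50 °C; then NaOAc (3 equiv), 60 °C
Reagents that add atoms: none
Why: Proposed new method: morpholine adds to the silyl ynone of 5 with loss of the silyl group (the known use of silyl ynones as beta-keto aldehyde equivalents) to give 11, whose only soft nucleophilic carbon, C8a, adds in acetic acid to the alkyne carbon C4a of 10 and, after proton transfer, gives the 5-aminodienone 12; this is the Michael stage of the acid-promoted Bohlmann–Rahtz pyridine synthesis, here with a tertiary enaminone so that no pyridine can form. Ring B closes first: the C3 carbonyl oxygen of 12 adds to the iminium carbon C1 (6π-oxa-electrocyclisation of the 1-oxatriene, formally 6-exo-trig) and morpholine leaves, the known ring closure of 5-aminopenta-2,4-dienones to pyrylium salts, giving 13. Acetate then takes a proton from the 4-methyl group (C5), and the exocyclic carbon of the 4-methylidene-4H-pyran 14 attacks the acetal-activated lactone carbonyl C6 (6-exo-trig Claisen-type acylation; closest known reaction type: C-acylation and carbonyl condensation of 4-methylpyrylium anhydrobases with acid chlorides, anhydrides and aldehydes), which closes ring A; the tetrahedral intermediate expels the acetal oxygen, 2,2-dimethylpropanal is lost from the hemiacetal, and loss of a C5 proton from the regenerated pyrylium ion gives neutral 15, which should make the sequence irreversible. No stereocentre is formed: C7 is the quaternary carbon of step 1, it has no alpha hydrogen and stays tetrahedral throughout, and its acetal is consumed as leaving group and as protecting group of the tertiary alcohol. The step needs the union to occur through carbon at the alkyne of 10 (secured by the higher electrophilicity of the ynone over the dienone carbons and by the protic acid medium, which favours proton transfer over the [2+2] pathway of enamines with alkynes), and it needs ring A to close from C5 alone, which the structure secures because C5 is the only carbon of 14 that can reach C6 through an unstrained six-membered transition state (the ring carbon C4 would give a bridged bicycle) and because the 4-methyl protons are far more acidic than the doubly vinylogous CH of the side chain, so that the (S) centre is not at risk.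

Step 7
Reactants: 15 (7S)-3-[(1E,3E,5S)-3,5-dimethylhepta-1,3-dien-1-yl]-7-hydroxy-7-methyl-6H-isochromene-6,8(7H)-dione
Product: 16 (7S)-3-[(1E,3E,5S)-3,5-dimethylhepta-1,3-dien-1-yl]-7-methyl-6,8-dioxo-7,8-dihydro-6H-isochromen-7-yl propanoate
Conditions: (EtCO)2O (5 equiv), 4-(dimethylamino)pyridine (1 equiv), CH2Cl2, 0 °C → rt
Reagents that add atoms: propanoic anhydride CCC(=O)OC(=O)CC
Why: Nucleophile-catalysed acylation of the tertiary alpha-ketol hydroxyl, the reaction type by which 7-O-acyl derivatives of this ring system are made from their 7-hydroxy precursors; C7 is not involved.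

Step 8
Reactants: 16 (7S)-3-[(1E,3E,5S)-3,5-dimethylhepta-1,3-dien-1-yl]-7-methyl-6,8-dioxo-7,8-dihydro-6H-isochromen-7-yl propanoate
Product: 17 sclerketide B, (7R)-5-chloro-3-[(1E,3E,5S)-3,5-dimethylhepta-1,3-dien-1-yl]-7-methyl-6,8-dioxo-7,8-dihydro-6H-isochromen-7-yl propanoate
Conditions: N-chlorosuccinimide (1.05 equiv), MeCN, 0 °C → rt, dark
Reagents that add atoms: N-chlorosuccinimide O=C1CCC(=O)N1Cl
Why: Electrophilic chlorination at C5, the alpha carbon of the doubly vinylogous ester O2–C3=C4–C4a=C5–C6=O and the most nucleophilic carbon of the chromophore, a reaction type known on 7-acyloxy compounds of this ring system that carry the same dienyl chain; the descriptor at C7 changes from S to R only through the CIP ranking.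

## Compound list

1 | (2S,5S)-2-tert-butyl-5-methyl-1,3-dioxolan-4-one | C[C@@H]1O[C@H](C(C)(C)C)OC1=O | starting material
2 | 3-(trimethylsilyl)prop-2-ynal | C[Si](C)(C)C#CC=O | starting material
3 | lithium (2S)-2-tert-butyl-5-methyl-1,3-dioxol-4-olate | [Li]OC1=C(C)O[C@H](C(C)(C)C)O1 | intermediate
4 | (2S,5R)-2-tert-butyl-5-[1-hydroxy-3-(trimethylsilyl)prop-2-yn-1-yl]-5-methyl-1,3-dioxolan-4-one (both carbinol epimers) | C[C@]1(C(O)C#C[Si](C)(C)C)O[C@H](C(C)(C)C)OC1=O | intermediate
5 | (2S,5R)-2-tert-butyl-5-methyl-5-[3-(trimethylsilyl)prop-2-ynoyl]-1,3-dioxolan-4-one | C[C@]1(C(=O)C#C[Si](C)(C)C)O[C@H](C(C)(C)C)OC1=O | intermediate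
6 | (S)-2-methylbutan-1-ol | CC[C@H](C)CO | starting material
7 | (S)-2-methylbutanal | CC[C@H](C)C=O | intermediate
8 | (2E,4S)-2,4-dimethylhex-2-enal | O=C/C(C)=C/[C@@H](C)CC | intermediate
9 | (2E,4E,6S)-N-methoxy-N,4,6-trimethylocta-2,4-dienamide | CON(C)C(=O)/C=C/C(C)=C/[C@@H](C)CC | intermediate
10 | (5E,7E,9S)-7,9-dimethylundeca-5,7-dien-2-yn-4-one | CC#CC(=O)/C=C/C(C)=C/[C@@H](C)CC | intermediate
11 | (2S,5R)-2-tert-butyl-5-methyl-5-[(2E)-3-(morpholin-4-yl)prop-2-enoyl]-1,3-dioxolan-4-one | C[C@]1(C(=O)/C=C/N2CCOCC2)O[C@H](C(C)(C)C)OC1=O | intermediate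
12 | (2S,5R)-2-tert-butyl-5-methyl-5-[(6E,8E,10S)-3,8,10-trimethyl-2-(morpholin-4-ylmethylidene)-5-oxododeca-3,6,8-trienoyl]-1,3-dioxolan-4-one (geometry of the two new C=C bonds labile) | C[C@]1(C(=O)C(=CN2CCOCC2)C(C)=CC(=O)/C=C/C(C)=C/[C@@H](C)CC)O[C@H](C(C)(C)C)OC1=O | intermediate
13 | 5-{[(2S,4R)-2-tert-butyl-4-methyl-5-oxo-1,3-dioxolan-4-yl]carbonyl}-2-[(1E,3E,5S)-3,5-dimethylhepta-1,3-dien-1-yl]-4-methylpyrylium acetate | C[C@]1(C(=O)c2c[o+]c(/C=C/C(C)=C/[C@@H](C)CC)cc2C)O[C@H](C(C)(C)C)OC1=O.CC(=O)[O-] | intermediate
14 | (2S,5R)-2-tert-butyl-5-({6-[(1E,3E,5S)-3,5-dimethylhepta-1,3-dien-1-yl]-4-methylidene-4H-pyran-3-yl}carbonyl)-5-methyl-1,3-dioxolan-4-one | C[C@]1(C(=O)C2=COC(/C=C/C(C)=C/[C@@H](C)CC)=CC2=C)O[C@H](C(C)(C)C)OC1=O | intermediate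
15 | (7S)-3-[(1E,3E,5S)-3,5-dimethylhepta-1,3-dien-1-yl]-7-hydroxy-7-methyl-6H-isochromene-6,8(7H)-dione | O[C@]1(C)C(=O)C2=COC(/C=C/C(C)=C/[C@@H](C)CC)=CC2=CC1=O | intermediate
16 | (7S)-3-[(1E,3E,5S)-3,5-dimethylhepta-1,3-dien-1-yl]-7-methyl-6,8-dioxo-7,8-dihydro-6H-isochromen-7-yl propanoate | CCC(=O)O[C@]1(C)C(=O)C2=COC(/C=C/C(C)=C/[C@@H](C)CC)=CC2=CC1=O | intermediate
17 | sclerketide B, (7R)-5-chloro-3-[(1E,3E,5S)-3,5-dimethylhepta-1,3-dien-1-yl]-7-methyl-6,8-dioxo-7,8-dihydro-6H-isochromen-7-yl propanoate | CCC(=O)O[C@]1(C)C(=O)C2=COC(/C=C/C(C)=C/[C@@H](C)CC)=CC2=C(Cl)C1=O | target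

Total step count: 8.
Longest linear sequence: 6 steps (6 → 8 → 9 → 10 → 15 → 16 → 17); the second branch (1 → 4 → 5) has 2 steps before the union.

Steps most likely to fail

1. Step 6 (proposed new method). The intermolecular conjugate addition of the hindered enaminone to the beta-substituted ynone may be slow, and the methylidene pyran may be intercepted by morpholine or acetate at C1 before it acylates. The fallback is the known hydroxylative dearomatisation route to the same alcohol. It sets out from 8. A Horner–Wadsworth–Emmons reaction with diethyl [3-(trimethylsilyl)prop-2-yn-1-yl]phosphonate (LiN(SiMe3)2, THF) would give trimethyl[(3E,5E,7S)-5,7-dimethylnona-3,5-dien-1-yn-1-yl]silane F1, and K2CO3 in MeOH the enyne (3E,5E,7S)-5,7-dimethylnona-3,5-dien-1-yne F2. Sonogashira coupling (Pd(PPh3)2Cl2, CuI, Et3N) with 6-bromo-2,4-dihydroxy-3-methylbenzaldehyde F3 would give 6-[(3E,5E,7S)-5,7-dimethylnona-3,5-dien-1-yn-1-yl]-2,4-dihydroxy-3-methylbenzaldehyde F4. Enantioselective oxidative dearomatisation with [Cu(MeCN)4]PF6, the (+)-sparteine surrogate diamine and O2 at −78 °C would give the vinylogous acid (5S)-2-[(3E,5E,7S)-5,7-dimethylnona-3,5-dien-1-yn-1-yl]-4,5-dihydroxy-5-methyl-6-oxocyclohexa-1,3-diene-1-carbaldehyde F5. Cycloisomerisation of F5 in phosphate buffer or with catalytic CuI would close the pyran and come back to the route at 15.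

2. Step 8. The electrophile may show poor site selectivity, attacking the electron-rich diene of the side chain or chlorinating twice. In the fallback chlorine is carried in with the ynone. It sets out from 9: addition of LiC≡CCH2Cl (3-chloroprop-1-yne, n-BuLi, THF, −78 °C) would give (5E,7E,9S)-1-chloro-7,9-dimethylundeca-5,7-dien-2-yn-4-one F6. F6 would take the place of 10 in step 6, where the 4-chloromethylpyrylium ion would lose a proton to the chloromethylidene pyran and close ring A to (7R)-5-chloro-3-[(1E,3E,5S)-3,5-dimethylhepta-1,3-dien-1-yl]-7-hydroxy-7-methyl-6H-isochromene-6,8(7H)-dione F7. Propanoylation of F7 as in step 7 would come back to the route at 17.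

3. Step 1. The enolate may decompose above −78 °C, or the hindered lithium aldolate may revert (retro-aldol) during the quench, giving low conversion. In the fallback the aldol and the oxidation are replaced by a C-acylation. It sets out from 1: the enolate 3 would be treated at −78 °C with 3-(trimethylsilyl)prop-2-ynoyl chloride F8 (from the acid and (COCl)2). Since the product has no alpha hydrogen the acylation cannot be reversed by proton transfer, and it would come back to the route at 5.

## Further compounds

F1 | step 6 | trimethyl[(3E,5E,7S)-5,7-dimethylnona-3,5-dien-1-yn-1-yl]silane | C[Si](C)(C)C#C/C=C/C(C)=C/[C@@H](C)CC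
F2 | step 6 | (3E,5E,7S)-5,7-dimethylnona-3,5-dien-1-yne | C#C/C=C/C(C)=C/[C@@H](C)CC
F3 | step 6 | 6-bromo-2,4-dihydroxy-3-methylbenzaldehyde | O=Cc1c(Br)cc(O)c(C)c1O
F4 | step 6 | 6-[(3E,5E,7S)-5,7-dimethylnona-3,5-dien-1-yn-1-yl]-2,4-dihydroxy-3-methylbenzaldehyde | O=Cc1c(C#C/C=C/C(C)=C/[C@@H](C)CC)cc(O)c(C)c1O
F5 | step 6 | (5S)-2-[(3E,5E,7S)-5,7-dimethylnona-3,5-dien-1-yn-1-yl]-4,5-dihydroxy-5-methyl-6-oxocyclohexa-1,3-diene-1-carbaldehyde | O=CC1=C(C#C/C=C/C(C)=C/[C@@H](C)CC)C=C(O)[C@](C)(O)C1=O
F6 | step 8 | (5E,7E,9S)-1-chloro-7,9-dimethylundeca-5,7-dien-2-yn-4-one | ClCC#CC(=O)/C=C/C(C)=C/[C@@H](C)CC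
F7 | step 8 | (7R)-5-chloro-3-[(1E,3E,5S)-3,5-dimethylhepta-1,3-dien-1-yl]-7-hydroxy-7-methyl-6H-isochromene-6,8(7H)-dione | O[C@]1(C)C(=O)C2=COC(/C=C/C(C)=C/[C@@H](C)CC)=CC2=C(Cl)C1=O
F8 | step 1 | 3-(trimethylsilyl)prop-2-ynoyl chloride | C[Si](C)(C)C#CC(Cl)=O
A1 | direct plan | 2-methylcyclopentane-1,3-dione | CC1C(=O)CCC1=O
A2 | direct plan | 3,4-dichloro-1-methyl-2,5-dioxocyclopent-3-en-1-yl propanoate | CCC(=O)OC1(C)C(=O)C(Cl)=C(Cl)C1=O
A3 | direct plan | (1R)-3,4-dichloro-1-methyl-2,6-dioxocyclohex-3-en-1-yl propanoate | CCC(=O)O[C@]1(C)C(=O)CC(Cl)=C(Cl)C1=O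
A4 | direct plan | (1R,5E)-3,4-dichloro-5-[(dimethylamino)methylidene]-1-methyl-2,6-dioxocyclohex-3-en-1-yl propanoate | CCC(=O)O[C@]1(C)C(=O)/C(=C\N(C)C)C(Cl)=C(Cl)C1=O
A5 | direct plan | (3E,5E,7S)-5,7-dimethylnona-3,5-dien-2-one | CC(=O)/C=C/C(C)=C/[C@@H](C)CC
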